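**The task.** I counted turnovers. In the earlier runs L fell early, D then shrank while the product Q grew, and X stayed small, and I wanted to know which of them led in Thursday's and Friday's flasks.

| flask | L | J | remark | time |
|---|---|---|---|---|
| autumn | 0.050 M | 3.4 mM | run made earlier |  |
| winter | 0.050 M | 7.5 mM | run made earlier |  |
| midnight | 0.10 M | 5 mM | run made earlier |  |
| Thursday's | 0.050 M | 5.00 mM |  | 6.0 h |
| Friday's | 0.050 M | 5.00 mM |  | 12 h |

| run | time / h | L / % | X / % | Q / % | D / % |
|---|---|---|---|---|---|
| autumn | 1.50 | 4.6 | 2.1 | 7.8 | 70.4 |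
| autumn | 3.00 | 3.3 | 2.5 | 15.3 | 62.9 |
| autumn | 5.00 | 1.5 | 2.6 | 23.5 | 54.6 |
| autumn | 6.00 | 1.9 | 2.6 | 27.6 | 49.9 |
| winter | 0.833 | 8.4 | 2.1 | 3.2 | 62.9 |
| winter | 2.00 | 3.4 | 1.3 | 9.3 | 63.5 |
| winter | 4.00 | 2.5 | 2.0 | 18.4 | 54.1 |
| winter | 6.00 | 1.4 | 3.0 | 26.5 | 46.9 |
| midnight | 0.833 | 7.4 | 1.4 | 3.0 | 64.8 |
| midnight | 2.00 | 2.2 | 2.0 | 8.6 | 63.3 |
| midnight | 4.00 | 2.3 | 1.7 | 17.6 | 53.7 |
| midnight | 6.00 | 2.1 | 3.3 | 26.3 | 46.7 |

(readings scatter by 0.5 percentage points)

- which of these there is most of at the end, counted by the L in it, Thursday's (D / L / X / Q)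
- which of these there is most of at the end, counted by the L in it, Friday's (D / L / X / Q)
- amount of the one of these that there is most of at the end, in percent of the L charged, Thursday's
- amount of the one of these that there is most of at the end, in percent of the L charged, Friday's

**Reading D.** A first-order rate constant k is the fraction lost per hour, so a species lost by a first-order step falls as exp(−kt), and k is the logarithm of the ratio of two readings divided by the hours between them. At the last autumn reading D held 49.9% against 1.9% for L, so I followed D. The autumn run gave k = 0.0765 h⁻¹, the winter run 0.0758 h⁻¹ and the midnight run 0.0760 h⁻¹, although their J and L differed.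

**The count.** I called T = ln(2)/k = 9.06 h one turnover, the time in which D falls to half, and counted n = t/T. In the autumn run D + Q went from 78.2% to 77.5%, so Q gained about what D lost, and on this reckoning the two stand level at n = one. Thursday's count was 0.662, less than one, so D should lead; Friday's was 1.32, more than one, so Q should lead. For the amounts I interpolated the last D + Q of the autumn and winter runs to 5.00 mM of J, which gave a pool P = 75.9%. Then D = P exp(−kt) gave 48.0% for Thursday's flask, and Q = P − D gave 45.6% for Friday's.

**The forecast.** The forecast judged that “this step is first order in D and independent of J and L”, and named D at 48.7% for Thursday's flask and Q at 45.5% for Friday's. It chose the same species as I did, with amounts 0.70 percentage points above mine on Thursday's and 0.100 points below mine on Friday's.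

**The result.** Thursday's flask gave D at 48.9%, and Friday's gave Q at 44.9%.

    D → Q (k = 2.14 × 10⁻⁵ s⁻¹)
    L + J → G (k = 0.111 L mol⁻¹ s⁻¹)
    2 L → E (k = 0.00202 L mol⁻¹ s⁻¹)
    L ⇌ D (K = 26.0, k = 7.61 × 10⁻⁴ s⁻¹)
    L ⇌ X (K = 32.5, k = 1.72 × 10⁻⁵ s⁻¹)

**Not at rest.** Friday's flask had not come to rest at 12.0 h, with D still at 30.8% after 1.32 turnovers. Thursday's flask, left for 60.0 h, counts 6.62 turnovers, for which P exp(−kt) gives 0.771% of D where the flask holds 0.866%, with Q at 75.4%. Friday's flask, left for 120 h, holds Q at 76.5%, which is 32 points above its amount at 12.0 h.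

The readings are calculated for an exercise.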